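## Structural features

The target (29, C24H14O11) is an achiral, fully aromatic hexacycle without stereocentres, so every problem is one of regiochemistry. Ring A, a 3,5-dihydroxyphenyl group, is bound through an ether oxygen to B1 of ring B, a benzene with five oxygens: B1 (O-aryl), B2 (OH), B3 (H), B4 (OH), B5 and B6 (dioxin oxygens). A 1,4-dioxin (B5–O–D6 and B6–O–D1) fuses ring B to ring D, which carries in order D1 (dioxin O), D2 (OH), D3 (H), D4 (furan O), D5 (C–C bond to F6) and D6 (dioxin O). A furan (D4–O–F1, D5–F6) fuses ring D to ring F, a resorcinol with F3–OH and F5–OH, the latter in the bay opposite D6–O. Seven phenols on electron-rich rings, several in catechol, hydroquinone or phloroglucinol relationships, make the free compound and any partly deprotected intermediate prone to air oxidation, so the hydroxyls travel as methyl ethers to the last step. The difficulty is threefold: ring D has six different substituents in a fixed order, the dioxin can be fused in two orientations that differ only in which D oxygen meets which B carbon, and the bay between D6 and F5 is crowded. The key step uses the fact that D1 and D4 are para oxygens with the D6 oxygen and the D5 aryl group between them: these four carbons are the ring of an aryl alkoxy squarate and D2–D3 is a 1-methoxyvinyl unit, so ring expansion of a 4-hydroxy-4-(1-methoxyvinyl)cyclobutenone gives ring D with all six substituents placed.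

## Logic of the disconnections

**29 from 28.** The five O–CH3 bonds (D2, F3, F5 and two on ring A) are cut last. Methyl ethers survive every earlier condition (organolithiums, carbonate at 130 °C, copper catalysis, hydrogenolysis, peracid), and one reagent removes all five. The gain is that the seven phenols are never free together before the end. The demand is a Lewis-acid ether cleavage that spares diaryl ether, furan and dioxin C–O bonds, worked up without air.

**28 from 26 (through 27).** The B2–O and B4–O bonds are traced back to B2–CHO and B4–CHO. The formyl groups serve twice: they make B1 and B5 electrophilic (each is ortho to one and para to the other), and afterwards they become hydroxyls by peracid oxidation and methanolysis. The gain is that a penta-oxygenated benzene is reduced to a fluorinated dialdehyde. The demand is aryl migration, not hydride migration, in both oxidations.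

**26 from 25 and 24.** The B1–O bond to ring A is cut. B1 of 25 carries fluoride at a doubly activated position, and ring A enters as a plain phenol. The forward step needs fluoride displacement to outrun any exchange of the dioxin ether at B5, which the better leaving group secures.

**25 from 23.** The dioxin bond B5–O(D6) is cut. In 23 the D1 oxygen already sits on B6, the one ring B carbon meta to both formyl groups, while B5 and B1 are two equivalent activated C–F carbons. The closing bond therefore forms at an activated carbon, either fluoride gives the same product, and the ether already present cannot migrate because ipso attack at B6 has no acceptor to stabilise it. The opposite order (first ether on an activated carbon, closure on the central fluoride) was rejected. In that order the liberated phenoxide can attack the activated ether carbon ipso and exchange the two D oxygens through a spiro Meisenheimer intermediate (Smiles rearrangement) before the slow closure, so the orientation of the dioxin would rest on relative rates. The demand is that D6–OH and the formyl groups are unmasked only now (from 21 through 22).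

**21 from 13 and 20.** The bond B6–O(D1) is cut. It lies at an unactivated carbon and is made by copper-catalysed coupling with an aryl iodide. The formyl groups of 20 are masked as dioxolanes so that its fluorides are inert to the phenoxide. 13 has exactly one free hydroxyl (D1) with D6 still benzylated, which is the pattern the ring expansion delivers without any protecting-group step. The gain is a convergent union of the D/F half with ring B. The demand is a coupling of two ortho,ortho-disubstituted partners.

**20 from 18, 17 and 14.** The C–I bond and the two C–CHO bonds are cut. The C–H between the two fluorines of 18 is the most acidic position, and 17 comes from 14 by double halogen–lithium exchange and formylation. The demand is low temperature for the ortho-fluoro aryllithiums 15 and 19.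

**13 from 12.** The furan bond F1–O(D4) is cut. In 12 the D4 hydroxyl is ortho to the biaryl bond and F1 carries fluorine, while the D1 hydroxyl has no leaving group within reach. The gain is that the dibenzofuran becomes a biaryl whose axis already exists. The demand is substitution at a fluoride that is activated only inductively and sits in a crowded bay.

**12 from 9 (through 11 and 10).** The D3–D4 bond is cut, which opens ring D to a four-membered ring bearing a vinyl ether. All six substituents of ring D are then encoded in the order of two carbonyl additions. The demand is outward rotation of the hydroxyl in the ring opening.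

**9 from 6 and 7 (through 8).** The D1–D2 bond is cut. The metalated vinyl ether must add to the carbonyl next to the benzyloxy carbon, not to the vinylogous ester carbonyl.

**6 from 3 and 2 (through 4 and 5), and 2 from 1.** The D5–F6 bond is cut. 3 is symmetric, so the first addition has no regiochemical question. Acid then turns the adduct into the dione with loss of one benzyloxy group. The aryl bromide comes from bromination at the position between fluorine and methoxy.

## Other disconnections considered

**Alternative 1:** The cut is the biaryl bond D5–F6, made last on a substrate in which rings D and F are already linked twice: by the diaryl ether D4–O–F1 and by a tetraisopropyldisiloxane bridge between the two future bay oxygens (D6–O and F5–O). The forward key step is a transannular dehydrogenative aryl–aryl coupling of the 12-membered macrocycle A1 (a divalent palladium carboxylate under oxygen, or an organic oxidant) to give dibenzofuran A2.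
- In its favour: both coupling carbons lie between two oxygens and are the most electron-rich positions of their rings; the tether leaves D5–F6 as the only coupling that keeps both siloxane oxygens on one side; and the two rings come from separately made phenols without organolithium chemistry.
- Against it here: ring D of A1 needs oxygens at D6, D1, D2 and D4 in three different protection states next to two free C–H positions, and no short regiodefined route to such an arene is evident. The macrocycle must be closed across two meta-bridged arenes. Oxidation of so electron-rich a diaryl ether could turn to quinone formation or to coupling at D3 or F2.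
- Comparison: on structure the squarate route writes the ring D pattern in two additions, where the alternative must assemble it by substitution chemistry. On mechanism the ring expansion is unimolecular, needs no oxidant and has one course. The alternative is the equal of the chosen plan in what it delivers (a dibenzofuran with all ring D oxygens in place). It is the better in one respect: the crowded furan is closed under tether control, not by substitution at an unactivated fluoride as in step 5. The protection pattern of A2 (D1 benzylated, D6 set free together with F5) is the reverse of what the regiosecure dioxin sequence of steps 9 to 11 needs. Step count to the dibenzofuran stage is judged comparable.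

**Alternative 2:** The cut is the second dioxin bond B6–O(D1) with ring B in the quinone oxidation state. D6–O is already bound to B5 of chloroquinone A3, and under mild base the D1 phenoxide displaces the vinylic chloride at B6 by addition–elimination to give dioxin-fused quinone A4.
- In its favour: vinylogous substitution on a haloquinone runs near room temperature with weak base. The carbonyls at B1 and B4 arrive as the future oxygens, so no formyl-to-hydroxyl oxidation is needed; on this point the alternative is better than steps 11 and 12. It uses the same D/F catechol-type building block, so it is equal in convergence.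
- Against it here: D6–O must be attached before D1–O, the opposite of what the squarate-derived intermediates offer (D1 free, D6 benzylated), so protecting-group steps return. B5 of A3 is a vinylogous ester carbon, so the free D1 phenoxide could attack it ipso and exchange the two oxygens before closure, the quinone counterpart of a Smiles rearrangement. After reduction of A4 the B1 and B4 hydroxyls must be told apart and the more hindered one (B1) arylated with an electron-rich 3,5-dioxygenated ring, a copper-mediated coupling at a di-ortho-substituted phenol. A hydroquinone-like ring D beside a quinone also invites redox exchange.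
- Comparison: the alternative is milder and more economical in oxidation state. It is weaker in regiochemical security of the dioxin and clearly weaker in the ring A attachment, which the chosen plan does by displacement of an activated fluoride. Step count is judged similar or slightly longer.

**Alternative 3:** The cut removes ring F. Bonds F2–F3, F4–F5 and F5–F6 form in one photochemical operation from benzofuranyl diazoketone A5 and ynol ether A6: Wolff rearrangement to a heteroarylketene, (2+2) cycloaddition, four-electron opening, and six-electron closure onto C3 of the benzofuran. The product is dibenzofuranol A7.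
- In its favour: it is the close mechanistic relative of the chosen key step (both pass through a cyclobutenone and a dienylketene), so it is equal in mechanism class and pericyclic regiocontrol. It places the free F5 hydroxyl and the F3 ether unambiguously. The furan is part of the starting heterocycle, so no late furan closure is needed, which is better than step 5.
- Against it here: A7 carries hydrogen at D6. The second dioxin oxygen would have to be introduced afterwards at the most hindered position of the dibenzofuran, ortho to the D1 benzyl ether and in the bay opposite the F5 hydroxyl. No directing group is in place, and electrophilic oxidation would rather go to D3 or ring F. The approach also needs a diazo transfer, a volatile ynol ether and photochemical scale-up.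
- Comparison: the alternative solves the easier ring (F, a resorcinol) and leaves the hexasubstituted ring D incomplete, which is exactly the ring the squarate route builds in full. Step count to a D6-oxygenated dibenzofuran is judged longer.

Key step: step 4

Remark on the chemistry: 3 is taken as a purchasable squarate ester (otherwise one step from squaric acid and benzyl alcohol). 9 is racemic and its single stereocentre is erased in step 4. The atom mapping of 9 and 12 onto ring D (D4 = ring carbonyl carbon, D5 = aryl carbon, D6 = benzyloxy carbon, D1 = carbinol carbon, D2–D3 = vinyl ether) was checked against 29 and needs no correction. The tertiary hydroxyl of 9 is left free on purpose, because it becomes the one free hydroxyl (D1) that step 9 needs.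

## Route

Step 1
Reactants: 1 1-fluoro-3,5-dimethoxybenzene
Product: 2 2-bromo-1-fluoro-3,5-dimethoxybenzene
Conditions: NBS (1.0 equiv), MeCN, 0 °C to rt
Reagents that add atoms: N-bromosuccinimide, O=C1CCC(=O)N1Br
Why: Electrophilic aromatic bromination; the position between fluorine and methoxy is ortho to one methoxy and para to the other and is less hindered than the position between the two methoxy groups, so monobromination there is expected.

Step 2
Reactants: 2 2-bromo-1-fluoro-3,5-dimethoxybenzene; 3 dibenzyl squarate
Product: 6 3-(benzyloxy)-4-(2-fluoro-4,6-dimethoxyphenyl)cyclobut-3-ene-1,2-dione, via aryllithium 4 (not isolated), via squarate monoadduct 5 (not isolated)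
Conditions: n-BuLi, THF, −78 °C; add to 3, THF, −78 °C; aq NH4Cl; then conc. HCl (cat.), CH2Cl2, rt
Reagents that add atoms: water, O
Why: Bromine–lithium exchange gives 4, which is kept at −78 °C where loss of LiF to an aryne is slow, and 1,2-addition to one carbonyl of the symmetric squarate gives 5. Acid ionises the carbinol to an alkoxy-stabilised cyclobutenyl cation that takes up water at the benzyloxy carbon and expels benzyl alcohol, the known conversion of squarate ester adducts into 3-aryl-4-alkoxycyclobutenediones.

Step 3
Reactants: 6 3-(benzyloxy)-4-(2-fluoro-4,6-dimethoxyphenyl)cyclobut-3-ene-1,2-dione; 7 methyl vinyl ether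
Product: 9 racemic 3-(benzyloxy)-2-(2-fluoro-4,6-dimethoxyphenyl)-4-hydroxy-4-(1-methoxyvinyl)cyclobut-2-en-1-one, via 1-methoxyvinyllithium 8 (not isolated)
Conditions: 7, t-BuLi, THF, −78 to 0 °C; then 6, THF, −78 °C; cold H2O, aq NaHCO3
Reagents that add atoms: none
Why: α-Lithiation of the vinyl ether gives 8, which adds 1,2 to the carbonyl next to the benzyloxy carbon, because the other carbonyl is a vinylogous ester and is shielded by the di-ortho-substituted aryl ring (regioselective organolithium addition to an alkoxycyclobutenedione). The new stereocentre forms as a racemate and is erased in step 4; the non-acidic work-up protects the enol ether.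

Step 4
Reactants: 9 racemic 3-(benzyloxy)-2-(2-fluoro-4,6-dimethoxyphenyl)-4-hydroxy-4-(1-methoxyvinyl)cyclobut-2-en-1-one
Product: 12 3-(benzyloxy)-2-(2-fluoro-4,6-dimethoxyphenyl)-5-methoxybenzene-1,4-diol, via dienylketene 10 (not isolated), via cyclohexadienone 11 (not isolated)
Conditions: degassed toluene, 110 °C, Ar; crude product kept under Ar
Reagents that add atoms: none
Why: Heating opens the cyclobutenone by a conrotatory four-electron electrocyclic reaction in which the donor hydroxyl turns outward and the 1-methoxyvinyl group inward, giving dienylketene 10 with the vinyl group cis to the ketene-bearing carbon. A disrotatory six-electron electrocyclisation then joins the ketene carbon (D4) to the vinyl CH2 (D3) and closes ring D as dienone 11, and enolisation gives hydroquinone 12. The closest known reaction type is the Moore rearrangement of 4-alkenyl-4-hydroxycyclobutenones made from squarate esters. Ring D is the only ring closed, by pericyclic six-membered closure with aromatisation as driving force. No stereocentre is formed. The step needs the torquoselectivity described, since inward rotation of the hydroxyl would let it add to the ketene and give a butenolide; the stronger donor character of hydroxyl relative to the vinyl group secures it. Regiochemistry is not at stake because only one terminus can reach the ketene and the substituent order was fixed in steps 2 and 3. Degassed solvent keeps the electron-rich hydroquinone from oxidising to the quinone.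

Step 5
Reactants: 12 3-(benzyloxy)-2-(2-fluoro-4,6-dimethoxyphenyl)-5-methoxybenzene-1,4-diol
Product: 13 1-(benzyloxy)-3,7,9-trimethoxydibenzo[b,d]furan-2-ol
Conditions: Cs2CO3 (3 equiv), degassed NMP, 130 °C, Ar
Reagents that add atoms: none
Why: Intramolecular SNAr of the D4 phenoxide on the aryl fluoride (five-membered closure), the known route from 2'-fluorobiphenyl-2-ols to dibenzofurans. Both methoxy groups of ring F are meta to the C–F carbon, so they stabilise the Meisenheimer intermediate inductively and do not donate into it. The D1 phenoxide has no leaving group within reach.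

Step 6
Reactants: 14 1,5-dibromo-2,4-difluorobenzene
Product: 17 4,6-difluorobenzene-1,3-dicarbaldehyde, via dilithioarene 15 (not isolated), via bis-hemiaminal dialkoxide 16 (not isolated)
Conditions: t-BuLi (4.2 equiv), Et2O, −78 °C; DMF, −78 °C to rt; 2 M HCl
Reagents that add atoms: N,N-dimethylformamide, CN(C)C=O
Why: Double bromine–lithium exchange (each lithium stabilised by an ortho fluorine, kept cold to avoid aryne formation) followed by formylation with DMF; the tetrahedral adducts 16 collapse to the aldehydes only on acidic work-up.

Step 7
Reactants: 17 4,6-difluorobenzene-1,3-dicarbaldehyde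
Product: 18 2,2'-(4,6-difluoro-1,3-phenylene)bis(1,3-dioxolane)
Conditions: HOCH2CH2OH, p-TsOH (cat.), toluene, reflux, Dean–Stark
Reagents that add atoms: ethylene glycol, OCCO
Why: Acid-catalysed acetalisation with azeotropic removal of water; the dioxolanes switch off the SNAr activation of the two fluorides and tolerate the bases of steps 8 and 9.

Step 8
Reactants: 18 2,2'-(4,6-difluoro-1,3-phenylene)bis(1,3-dioxolane)
Product: 20 2,2'-(4,6-difluoro-5-iodo-1,3-phenylene)bis(1,3-dioxolane), via aryllithium 19 (not isolated)
Conditions: LiN(iPr)2, THF, −78 °C; I2, −78 °C to rt
Reagents that add atoms: iodine, II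
Why: Fluorine-directed ortho-lithiation at the C–H flanked by two fluorines, by far the most acidic ring position, then iodination of 19; the amide base follows acidity and is not drawn to the position between the acetals.

Step 9
Reactants: 13 1-(benzyloxy)-3,7,9-trimethoxydibenzo[b,d]furan-2-ol; 20 2,2'-(4,6-difluoro-5-iodo-1,3-phenylene)bis(1,3-dioxolane)
Product: 21 2,2'-{5-[(1-(benzyloxy)-3,7,9-trimethoxydibenzo[b,d]furan-2-yl)oxy]-4,6-difluoro-1,3-phenylene}bis(1,3-dioxolane)
Conditions: CuI (10 mol %), picolinic acid (20 mol %), K3PO4, degassed DMSO, 90 °C, Ar
Reagents that add atoms: none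
Why: Ullmann-type copper-catalysed O-arylation of the only free phenol (D1) with the aryl iodide, under ligand conditions known for ortho-substituted phenols. With the formyl groups masked the C–F carbons are not activated, so only the C–I bond reacts and the D1 oxygen is placed on the central carbon B6.

Step 10
Reactants: 21 2,2'-{5-[(1-(benzyloxy)-3,7,9-trimethoxydibenzo[b,d]furan-2-yl)oxy]-4,6-difluoro-1,3-phenylene}bis(1,3-dioxolane)
Product: 23 4,6-difluoro-5-[(1-hydroxy-3,7,9-trimethoxydibenzo[b,d]furan-2-yl)oxy]benzene-1,3-dicarbaldehyde, via debenzylated bis-acetal 22 (not isolated)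
Conditions: H2 (1 atm), Pd/C, EtOAc–EtOH, rt; filter; then 2 M HCl, THF, 45 °C
Reagents that add atoms: water, O
Why: Hydrogenolysis of the benzyl aryl ether frees D6–OH while acetals, aryl fluorides and diaryl ether are inert; acid hydrolysis of the dioxolanes is done only after the catalyst is removed, so the aldehydes never meet hydrogen.

Step 11
Reactants: 23 4,6-difluoro-5-[(1-hydroxy-3,7,9-trimethoxydibenzo[b,d]furan-2-yl)oxy]benzene-1,3-dicarbaldehyde; 24 3,5-dimethoxyphenol
Product: 26 pentacyclic dialdehyde carrying ring A (B1 3,5-dimethoxyphenoxy; B2 and B4 formyl; methyl ethers at D2 F3 F5), via fluoro dioxin dialdehyde 25 (not isolated)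
Conditions: K2CO3, DMF, rt; then 24, K2CO3, 60 °C
Reagents that add atoms: none
Why: Two SNAr reactions in sequence: the D6 phenoxide closes the dioxin on either of two equivalent fluorides that are ortho to one formyl group and para to the other (six-membered closure), and the remaining, equally activated fluoride of 25 is then displaced by the phenoxide of 24. The ether already present sits at B6, meta to both formyl groups, so no Smiles-type exchange of the D oxygens can occur and the orientation of the dioxin is fixed.

Step 12
Reactants: 26 pentacyclic dialdehyde carrying ring A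
Product: 28 pentamethyl ether of the target (B2 and B4 hydroxyl free), via bis-formate 27 (not isolated)
Conditions: mCPBA (2.5 equiv), CH2Cl2, 0 °C to rt; then K2CO3, MeOH, rt, Ar
Reagents that add atoms: 3-chloroperbenzoic acid, OOC(=O)c1cccc(Cl)c1
Why: Baeyer–Villiger oxidation of aryl aldehydes bearing ortho and para aryloxy donors (Dakin-type), in which the electron-rich aryl group migrates to give aryl formates; methanolysis of 27 releases the two phenols.

Step 13
Reactants: 28 pentamethyl ether of the target
Product: 29 target: 3,5-dihydroxyphenyl ether at B1 of the benzofuro-fused dibenzodioxin with hydroxyls at B2 B4 D2 F3 F5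
Conditions: BBr3 (excess), CH2Cl2, −78 °C to rt; MeOH, H2O, Ar
Reagents that add atoms: none
Why: Lewis-acid cleavage of the five aryl methyl ethers through aryloxyboron intermediates; diaryl ether, furan and dioxin C–O bonds are not cleaved, and air-free work-up protects the polyphenol.

## Compound list

1 | 1-fluoro-3,5-dimethoxybenzene | COc1cc(F)cc(OC)c1 | starting material
2 | 2-bromo-1-fluoro-3,5-dimethoxybenzene | COc1cc(F)c(Br)c(OC)c1 | intermediate
3 | dibenzyl squarate, 3,4-bis(benzyloxy)cyclobut-3-ene-1,2-dione | O=C1C(=O)C(OCc2ccccc2)=C1OCc1ccccc1 | starting material
4 | (2-fluoro-4,6-dimethoxyphenyl)lithium | [Li]c1c(F)cc(OC)cc1OC | intermediate (not isolated)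
5 | racemic 2,3-bis(benzyloxy)-4-(2-fluoro-4,6-dimethoxyphenyl)-4-hydroxycyclobut-2-en-1-one | O=C1C(OCc2ccccc2)=C(OCc2ccccc2)C1(O)c1c(F)cc(OC)cc1OC | intermediate (not isolated)
6 | 3-(benzyloxy)-4-(2-fluoro-4,6-dimethoxyphenyl)cyclobut-3-ene-1,2-dione | O=C1C(=O)C(OCc2ccccc2)=C1c1c(F)cc(OC)cc1OC | intermediate
7 | methyl vinyl ether | COC=C | starting material
8 | (1-methoxyvinyl)lithium | [Li]C(=C)OC | intermediate (not isolated)
9 | racemic 3-(benzyloxy)-2-(2-fluoro-4,6-dimethoxyphenyl)-4-hydroxy-4-(1-methoxyvinyl)cyclobut-2-en-1-one | O=C1C(c2c(F)cc(OC)cc2OC)=C(OCc2ccccc2)C1(O)C(OC)=C | intermediate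
10 | dienylketene: 3-(benzyloxy)-2-(2-fluoro-4,6-dimethoxyphenyl)-4-hydroxy-5-methoxyhexa-1,3,5-trien-1-one, vinyl group cis to the ketene-bearing carbon | O=C=C(c1c(F)cc(OC)cc1OC)/C(OCc1ccccc1)=C(/O)C(OC)=C | intermediate (not isolated)
11 | 3-(benzyloxy)-2-(2-fluoro-4,6-dimethoxyphenyl)-4-hydroxy-5-methoxycyclohexa-2,4-dien-1-one | O=C1CC(OC)=C(O)C(OCc2ccccc2)=C1c1c(F)cc(OC)cc1OC | intermediate (not isolated)
12 | 3-(benzyloxy)-2-(2-fluoro-4,6-dimethoxyphenyl)-5-methoxybenzene-1,4-diol | Oc1cc(OC)c(O)c(OCc2ccccc2)c1-c1c(F)cc(OC)cc1OC | intermediate
13 | 1-(benzyloxy)-3,7,9-trimethoxydibenzo[b,d]furan-2-ol | COc1cc2oc3cc(OC)cc(OC)c3c2c(OCc2ccccc2)c1O | intermediate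
14 | 1,5-dibromo-2,4-difluorobenzene | Fc1cc(F)c(Br)cc1Br | starting material
15 | (4,6-difluoro-1,3-phenylene)dilithium | [Li]c1cc([Li])c(F)cc1F | intermediate (not isolated)
16 | dilithium (4,6-difluoro-1,3-phenylene)bis[(dimethylamino)methanolate] | [Li]OC(N(C)C)c1cc(C(O[Li])N(C)C)c(F)cc1F | intermediate (not isolated)
17 | 4,6-difluorobenzene-1,3-dicarbaldehyde | O=Cc1cc(C=O)c(F)cc1F | intermediate
18 | 2,2'-(4,6-difluoro-1,3-phenylene)bis(1,3-dioxolane) | Fc1cc(F)c(C2OCCO2)cc1C1OCCO1 | intermediate
19 | [2,6-difluoro-3,5-bis(1,3-dioxolan-2-yl)phenyl]lithium | [Li]c1c(F)c(C2OCCO2)cc(C2OCCO2)c1F | intermediate (not isolated)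
20 | 2,2'-(4,6-difluoro-5-iodo-1,3-phenylene)bis(1,3-dioxolane) | Fc1c(I)c(F)c(C2OCCO2)cc1C1OCCO1 | intermediate
21 | 2,2'-{5-[(1-(benzyloxy)-3,7,9-trimethoxydibenzo[b,d]furan-2-yl)oxy]-4,6-difluoro-1,3-phenylene}bis(1,3-dioxolane) | COc1cc2oc3cc(OC)cc(OC)c3c2c(OCc2ccccc2)c1Oc1c(F)c(C2OCCO2)cc(C2OCCO2)c1F | intermediate
22 | 2-[2,6-difluoro-3,5-bis(1,3-dioxolan-2-yl)phenoxy]-3,7,9-trimethoxydibenzo[b,d]furan-1-ol | COc1cc2oc3cc(OC)cc(OC)c3c2c(O)c1Oc1c(F)c(C2OCCO2)cc(C2OCCO2)c1F | intermediate (not isolated)
23 | 4,6-difluoro-5-[(1-hydroxy-3,7,9-trimethoxydibenzo[b,d]furan-2-yl)oxy]benzene-1,3-dicarbaldehyde | COc1cc2oc3cc(OC)cc(OC)c3c2c(O)c1Oc1c(F)c(C=O)cc(C=O)c1F | intermediate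
24 | 3,5-dimethoxyphenol | COc1cc(O)cc(OC)c1 | starting material
25 | fluoro dioxin dialdehyde: pentacycle F/furan/D/dioxin/B with B6–O–D1 and B5–O–D6; B1 fluorine; B2 and B4 formyl; methoxy at D2, F3, F5 | COc1cc2oc3cc(OC)cc(OC)c3c2c2c1Oc1c(F)c(C=O)cc(C=O)c1O2 | intermediate (not isolated)
26 | the same pentacycle with B1 3,5-dimethoxyphenoxy; B2 and B4 formyl; methoxy at D2, F3, F5 | COc1cc2oc3cc(OC)cc(OC)c3c2c2c1Oc1c(Oc3cc(OC)cc(OC)c3)c(C=O)cc(C=O)c1O2 | intermediate
27 | bis-formate: as 26 with formyloxy groups at B2 and B4 | COc1cc2oc3cc(OC)cc(OC)c3c2c2c1Oc1c(Oc3cc(OC)cc(OC)c3)c(OC=O)cc(OC=O)c1O2 | intermediate (not isolated)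
28 | pentamethyl ether of the target: hydroxyl at B2 and B4; methoxy at D2, F3, F5 and at both meta positions of ring A | COc1cc2oc3cc(OC)cc(OC)c3c2c2c1Oc1c(Oc3cc(OC)cc(OC)c3)c(O)cc(O)c1O2 | intermediate
29 | target: B1 3,5-dihydroxyphenoxy; hydroxyl at B2, B4, D2, F3, F5; dioxin B6–O–D1 and B5–O–D6; furan D4–O–F1 and D5–F6 | Oc1cc(O)cc(Oc2c(O)cc(O)c3c2Oc2c(O)cc4oc5cc(O)cc(O)c5c4c2O3)c1 | target

## Step count and least certain steps

Total: 13 steps. Longest linear sequence: 10 steps (steps 1 to 5 and 9 to 13, from 1); the ring B branch (steps 6 to 8) has 3 steps.

**Step 4 (key step).** The likely failures are inward rotation of the hydroxyl during ring opening, so that it adds to the ketene and a butenolide forms; hydrolysis of the enol ether before or during heating; and air oxidation of the hydroquinone to the quinone during isolation. The fallback sets out from 6 and comes back at 13. The lithium alkoxide formed from 6 and 8 is trapped in the flask with Et3SiCl to give racemic 3-(benzyloxy)-2-(2-fluoro-4,6-dimethoxyphenyl)-4-(1-methoxyvinyl)-4-[(triethylsilyl)oxy]cyclobut-2-en-1-one F1, which has no hydroxyl to intercept the ketene. Thermolysis as in step 4 then gives the air-stable monosilyl ether 3-(benzyloxy)-2-(2-fluoro-4,6-dimethoxyphenyl)-5-methoxy-4-[(triethylsilyl)oxy]phenol F2. Under the conditions of step 5 with added CsF the silyl group is removed in the flask and the furan closes to 13.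

**Step 9.** The likely failure is slow coupling because both partners are ortho,ortho-disubstituted, with reductive loss of iodine from 20 and oxidative degradation of the electron-rich phenol. The fallback sets out from 13 and comes back at 25; it forms the two dioxin bonds in the opposite order by SNAr alone.
- 13 is protected at D1 (MOMCl, iPr2NEt) as 1-(benzyloxy)-3,7,9-trimethoxy-2-(methoxymethoxy)dibenzo[b,d]furan F3.
- Hydrogenolysis gives 3,7,9-trimethoxy-2-(methoxymethoxy)dibenzo[b,d]furan-1-ol F4.
- F4 is added (K2CO3, DMF, 0 °C) to an excess of 4,5,6-trifluorobenzene-1,3-dicarbaldehyde F5, prepared like 17 from the trifluoro analogue of 14. This gives 4,5-difluoro-6-{[3,7,9-trimethoxy-2-(methoxymethoxy)dibenzo[b,d]furan-1-yl]oxy}benzene-1,3-dicarbaldehyde F6.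
- Aqueous HCl in THF removes the acetal protecting group to give 4,5-difluoro-6-[(2-hydroxy-3,7,9-trimethoxydibenzo[b,d]furan-1-yl)oxy]benzene-1,3-dicarbaldehyde F7, and K2CO3 in DMF closes the dioxin on the central fluoride to give 25.
- The weakness of this order is loss of regiocontrol by Smiles-type exchange of the two D oxygens at the activated ether carbon before the slow closure. That is why it is the fallback and not the route.

**Step 5.** The likely failure is slow substitution at a hindered fluoride that is activated only inductively, with oxidation or benzyl transfer of the hydroquinone dianion at the temperature needed. The fallback sets out from 12 and comes back at 13; it changes the mechanism to elimination–addition. Excess LiTMP (lithium 2,2,6,6-tetramethylpiperidide) in THF from −78 °C to rt deprotonates both hydroxyls and the ring F proton between fluorine and methoxy. Loss of LiF gives the aryne 3-(benzyloxy)-2-(4,6-dimethoxy-2,3-didehydrophenyl)-5-methoxybenzene-1,4-diol F8 (as its lithium phenoxides). The D4 phenoxide adds to the aryne carbon that carried fluorine (five-membered closure, with the charge ending next to methoxy), and protonation gives 13.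

**Step 12.** The likely failure is competing hydride migration to give carboxylic acids, because the donors are aryloxy groups and each formyl group has the other as a meta acceptor; peracid attack on the electron-rich rings D, F and A is a second risk. The fallback sets out from 26 and comes back at 28. MeMgBr adds to both aldehydes to give the bis(1-hydroxyethyl) compound F9 (diastereomer mixture). MnO2 oxidises it to the diacetyl compound F10. Baeyer–Villiger oxidation of the aryl methyl ketones with mCPBA, where only aryl migration competes, gives the diacetate F11, and methanolysis (K2CO3, MeOH) gives 28.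

**Step 6.** The likely failure is incomplete second exchange, proton transfer from the acidic C–H between the fluorines to an aryllithium, or loss of LiF to an aryne if the temperature rises. The fallback sets out from 14 and comes back at 18; it works stepwise with magnesium reagents, which are stable toward these pathways. One exchange with iPrMgCl·LiCl and DMF gives 5-bromo-2,4-difluorobenzaldehyde F12. Acetalisation gives 2-(5-bromo-2,4-difluorophenyl)-1,3-dioxolane F13. A second exchange and formylation gives 5-(1,3-dioxolan-2-yl)-2,4-difluorobenzaldehyde F14, and acetalisation as in step 7 gives 18.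

## Further compounds

F1 | step 4 | racemic 3-(benzyloxy)-2-(2-fluoro-4,6-dimethoxyphenyl)-4-(1-methoxyvinyl)-4-[(triethylsilyl)oxy]cyclobut-2-en-1-one | O=C1C(c2c(F)cc(OC)cc2OC)=C(OCc2ccccc2)C1(O[Si](CC)(CC)CC)C(OC)=C
F2 | step 4 | 3-(benzyloxy)-2-(2-fluoro-4,6-dimethoxyphenyl)-5-methoxy-4-[(triethylsilyl)oxy]phenol | Oc1cc(OC)c(O[Si](CC)(CC)CC)c(OCc2ccccc2)c1-c1c(F)cc(OC)cc1OC
F3 | step 9 | 1-(benzyloxy)-3,7,9-trimethoxy-2-(methoxymethoxy)dibenzo[b,d]furan | COCOc1c(OC)cc2oc3cc(OC)cc(OC)c3c2c1OCc1ccccc1
F4 | step 9 | 3,7,9-trimethoxy-2-(methoxymethoxy)dibenzo[b,d]furan-1-ol | COCOc1c(OC)cc2oc3cc(OC)cc(OC)c3c2c1O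
F5 | step 9 | 4,5,6-trifluorobenzene-1,3-dicarbaldehyde | O=Cc1cc(C=O)c(F)c(F)c1F
F6 | step 9 | 4,5-difluoro-6-{[3,7,9-trimethoxy-2-(methoxymethoxy)dibenzo[b,d]furan-1-yl]oxy}benzene-1,3-dicarbaldehyde | COCOc1c(OC)cc2oc3cc(OC)cc(OC)c3c2c1Oc1c(F)c(F)c(C=O)cc1C=O
F7 | step 9 | 4,5-difluoro-6-[(2-hydroxy-3,7,9-trimethoxydibenzo[b,d]furan-1-yl)oxy]benzene-1,3-dicarbaldehyde | COc1cc2oc3cc(OC)cc(OC)c3c2c(Oc2c(F)c(F)c(C=O)cc2C=O)c1O
F8 | step 5 | aryne 3-(benzyloxy)-2-(4,6-dimethoxy-2,3-didehydrophenyl)-5-methoxybenzene-1,4-diol | COC1=CC(OC)=C(c2c(O)cc(OC)c(O)c2OCc2ccccc2)C#C1
F9 | step 12 | bis(1-hydroxyethyl) analogue of 26 at B2 and B4 (diastereomer mixture) | COc1cc2oc3cc(OC)cc(OC)c3c2c2c1Oc1c(Oc3cc(OC)cc(OC)c3)c(C(C)O)cc(C(C)O)c1O2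
F10 | step 12 | diacetyl analogue of 26 at B2 and B4 | COc1cc2oc3cc(OC)cc(OC)c3c2c2c1Oc1c(Oc3cc(OC)cc(OC)c3)c(C(C)=O)cc(C(C)=O)c1O2
F11 | step 12 | diacetate of 28 at B2 and B4 | COc1cc2oc3cc(OC)cc(OC)c3c2c2c1Oc1c(Oc3cc(OC)cc(OC)c3)c(OC(C)=O)cc(OC(C)=O)c1O2
F12 | step 6 | 5-bromo-2,4-difluorobenzaldehyde | O=Cc1cc(Br)c(F)cc1F
F13 | step 6 | 2-(5-bromo-2,4-difluorophenyl)-1,3-dioxolane | Fc1cc(F)c(C2OCCO2)cc1Br
F14 | step 6 | 5-(1,3-dioxolan-2-yl)-2,4-difluorobenzaldehyde | O=Cc1cc(C2OCCO2)c(F)cc1F
A1 | alternative 1 | 12-membered macrocycle: diaryl ether D4–O–F1 with a tetraisopropyldisiloxane bridge from D6–O to F5–O; D1 benzyloxy; D2 and F3 methoxy | COc1cc2Oc3cc(OC)cc(c3)O[Si](C(C)C)(C(C)C)O[Si](C(C)C)(C(C)C)Oc(c2)c1OCc1ccccc1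
A2 | alternative 1 | dibenzofuran with the disiloxane bridge across the bay oxygens | COc1cc2oc3cc(OC)cc4c3c2c(c1OCc1ccccc1)O[Si](C(C)C)(C(C)C)O[Si](C(C)C)(C(C)C)O4
A3 | alternative 2 | 3-chloro-2-[(2-hydroxy-3,7,9-trimethoxydibenzo[b,d]furan-1-yl)oxy]-5-methoxycyclohexa-2,5-diene-1,4-dione | COc1cc2oc3cc(OC)cc(OC)c3c2c(OC2=C(Cl)C(=O)C(OC)=CC2=O)c1O
A4 | alternative 2 | dioxin-fused methoxy-1,4-benzoquinone (ring B in the quinone state) | COc1cc2oc3cc(OC)cc(OC)c3c2c2c1OC1=C(O2)C(=O)C=C(OC)C1=O
A5 | alternative 3 | 1-[5-(benzyloxy)-6-methoxybenzofuran-2-yl]-2-diazoethan-1-one | COc1cc2oc(C(=O)C=[N+]=[N-])cc2cc1OCc1ccccc1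
A6 | alternative 3 | ethoxyacetylene | CCOC#C
A7 | alternative 3 | 8-(benzyloxy)-3-ethoxy-7-methoxydibenzo[b,d]furan-1-ol | COc1cc2oc3cc(OCC)cc(O)c3c2cc1OCc1ccccc1
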